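**Retrosynthetic overview**

- The last C–C bond made is the ketone carbon–α-carbon bond of the enone, formed by Rh-catalysed hydroacylation of a 2,4-bis(silyloxy)phenylacetylene with the complete chroman salicylaldehyde; only fluoride desilylation follows.
- The enabling feature is the free phenol on C5 of the chroman benzene ring, ortho to C6 that carries the carbonyl carbon. As a phenoxide it binds Rh and holds the acyl–Rh–H unit in a five-membered O,C-chelate (no decarbonylation, no protecting group), and the same OH steers the preceding formylation to C6.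
- The dihydropyran ring is the only ring built. Its O1–C2 bond is closed by acid cyclodehydration of a tertiary alcohol onto one of two rotationally equivalent phenols of a 2,6-dioxygenated 4-methoxybenzyl unit, so no regiochemical choice arises; the prenyl group is made from allyl by cross-metathesis after the acid step.
- The C3 stereocentre comes from Evans allylation of an N-(3-arylpropanoyl) imide; the arylpropanoic acid comes from 5-methoxyresorcinol by MOM protection, ortho-lithiation/formylation, Doebner condensation and hydrogenation.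
- Ring order: both benzene rings are bought; the pyran ring is closed before the fragment union. The alkyne comes from 2,4-dihydroxybenzaldehyde by silylation and one-carbon homologation.

Key step: step 14

Remark on the chemistry: the single stereocentre, C3 of the chroman, is R (CIP order C2 > C4 > prenyl CH2 > H). Both enantiomers of 4-benzyloxazolidin-2-one are commercial, and the R auxiliary is the one that delivers it.

**Route**

Step 1
Reactants: 1 5-methoxyresorcinol
Product: 2 1-methoxy-3,5-bis(methoxymethoxy)benzene
Conditions: NaH, MOMCl, DMF, 0 °C → rt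
Reagents that add atoms: chloromethyl methyl ether (MOMCl), COCCl
Why: Double Williamson O-alkylation of the phenoxides installs two MOM acetals that later act as ortho-directing groups and are removable with mild acid.

Step 2
Reactants: 2 1-methoxy-3,5-bis(methoxymethoxy)benzene
Product: 4 4-methoxy-2,6-bis(methoxymethoxy)benzaldehyde, via aryllithium 3 (not isolated)
Conditions: n-BuLi, THF, 0 °C → rt; DMF, −78 °C → rt; aq NH4Cl
Reagents that add atoms: N,N-dimethylformamide (DMF), CN(C)C=O
Why: Directed ortho-metalation should occur at the ring carbon flanked by the two OMOM groups (the most acidic, doubly chelated site), and formylation of the aryllithium with DMF should give the symmetric aldehyde.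

Step 3
Reactants: 4 4-methoxy-2,6-bis(methoxymethoxy)benzaldehyde
Product: 6 (E)-3-[4-methoxy-2,6-bis(methoxymethoxy)phenyl]acrylic acid, via arylidenemalonic acid 5 (not isolated)
Conditions: malonic acid, pyridine, piperidine (cat.), 90 °C
Reagents that add atoms: malonic acid, O=C(O)CC(=O)O
Why: Knoevenagel–Doebner condensation with decarboxylation of the arylidenemalonic acid should give the E-cinnamic acid under basic conditions that leave the MOM acetals intact.

Step 4
Reactants: 6 (E)-3-[4-methoxy-2,6-bis(methoxymethoxy)phenyl]acrylic acid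
Product: 7 3-[4-methoxy-2,6-bis(methoxymethoxy)phenyl]propanoic acid
Conditions: H2 (1 atm), 10% Pd/C, EtOAc, rt
Reagents that add atoms: none
Why: Heterogeneous catalytic hydrogenation should saturate only the conjugated C=C, since aryl MOM ethers and the arene are inert at 1 atm.

Step 5
Reactants: 7 3-[4-methoxy-2,6-bis(methoxymethoxy)phenyl]propanoic acid; 8 (R)-4-benzyloxazolidin-2-one
Product: 10 (R)-4-benzyl-3-{3-[4-methoxy-2,6-bis(methoxymethoxy)phenyl]propanoyl}oxazolidin-2-one, via mixed pivalic anhydride 9 (not isolated)
Conditions: PivCl, Et3N, THF, −20 °C; then 8, LiCl, −20 °C → rt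
Reagents that add atoms: none
Why: N-acylation of the oxazolidinone through the mixed pivalic anhydride (LiCl/Et3N variant) is the standard entry to an Evans imide and touches no stereocentre.

Step 6
Reactants: 10 (R)-4-benzyl-3-{3-[4-methoxy-2,6-bis(methoxymethoxy)phenyl]propanoyl}oxazolidin-2-one
Product: 12 (R)-4-benzyl-3-{(R)-2-[4-methoxy-2,6-bis(methoxymethoxy)benzyl]pent-4-enoyl}oxazolidin-2-one, via sodium enolate 11 (not isolated)
Conditions: NaHMDS, THF, −78 °C; allyl iodide, −78 → −45 °C
Reagents that add atoms: allyl iodide, C=CCI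
Why: Evans asymmetric alkylation: the chelated Z-enolate should be attacked by allyl iodide on the face opposite the C4 benzyl group of the R auxiliary, which sets the new α-centre as R (the future C3 of the chroman).

Step 7
Reactants: 12 (R)-4-benzyl-3-{(R)-2-[4-methoxy-2,6-bis(methoxymethoxy)benzyl]pent-4-enoyl}oxazolidin-2-one
Product: 13 methyl (R)-2-[4-methoxy-2,6-bis(methoxymethoxy)benzyl]pent-4-enoate
Conditions: MeMgBr, MeOH, CH2Cl2, 0 °C
Reagents that add atoms: methanol (as bromomagnesium methoxide), CO
Why: Transesterification with magnesium methoxide should cleave the exocyclic imide carbonyl selectively, release the auxiliary for recovery and leave the α-centre unepimerised.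

Step 8
Reactants: 13 methyl (R)-2-[4-methoxy-2,6-bis(methoxymethoxy)benzyl]pent-4-enoate
Product: 15 (R)-3-[4-methoxy-2,6-bis(methoxymethoxy)benzyl]-2-methylhex-5-en-2-ol, via methyl ketone 14 (not isolated)
Conditions: MeMgBr (excess), LaCl3·2LiCl (0.3 equiv), THF, 0 °C → rt; aq NH4Cl
Reagents that add atoms: methylmagnesium bromide, C[Mg]Br
Why: Double Grignard addition to the ester through the methyl ketone should give the gem-dimethyl carbinol, the lanthanum salt favouring addition over enolisation so that the adjacent stereocentre is kept.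

Step 9
Reactants: 15 (R)-3-[4-methoxy-2,6-bis(methoxymethoxy)benzyl]-2-methylhex-5-en-2-ol
Product: 17 (R)-3-allyl-7-methoxy-2,2-dimethylchroman-5-ol, via triol 16 (not isolated)
Conditions: conc. HCl (cat.), MeOH, 40 °C; then solvent switch, p-TsOH·H2O (cat.), toluene, 60 °C
Reagents that add atoms: none
Why: Acid methanolysis of both MOM acetals should give the triol, whose tertiary alcohol ionises and is captured by a neighbouring phenol oxygen (SN1 cyclodehydration to the six-membered ether); the two ortho-phenols are exchanged by rotation about the aryl–CH2 bond so only one chroman can form, C3 is not a reacting centre, and the monosubstituted allyl alkene is not protonated under these conditions.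

Step 10
Reactants: 17 (R)-3-allyl-7-methoxy-2,2-dimethylchroman-5-ol
Product: 18 (R)-7-methoxy-2,2-dimethyl-3-(3-methylbut-2-en-1-yl)chroman-5-ol
Conditions: Grubbs II (5 mol%), 2-methyl-2-butene/CH2Cl2, 40 °C
Reagents that add atoms: 2-methyl-2-butene, CC=C(C)C
Why: Olefin cross-metathesis of the terminal allyl group with excess 2-methyl-2-butene should convert it into the prenyl group with loss of propene, and the catalyst tolerates the free phenol.

Step 11
Reactants: 18 (R)-7-methoxy-2,2-dimethyl-3-(3-methylbut-2-en-1-yl)chroman-5-ol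
Product: 20 (R)-5-hydroxy-7-methoxy-2,2-dimethyl-3-(3-methylbut-2-en-1-yl)chroman-6-carbaldehyde, via salicyl alcohol 19 (not isolated)
Conditions: MgCl2, Et3N, (CH2O)n, MeCN, reflux; cold dilute HCl work-up
Reagents that add atoms: paraformaldehyde (formaldehyde), C=O
Why: Magnesium-mediated ortho-formylation (Casnati–Skattebøl) should deliver formaldehyde within the magnesium phenoxide to C6, the only free position ortho to the C5–OH, and a second formaldehyde oxidises the salicyl alcohol in situ, so C8 is untouched and the prenyl group sees no strong acid.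

Step 12
Reactants: 21 2,4-dihydroxybenzaldehyde
Product: 22 2,4-bis(tert-butyldimethylsilyloxy)benzaldehyde
Conditions: TBSCl, imidazole, DMF, rt
Reagents that add atoms: tert-butyldimethylsilyl chloride (TBSCl), CC(C)(C)[Si](C)(C)Cl
Why: Silylation of both phenols should give aryl silyl ethers that survive strong non-nucleophilic base and rhodium catalysis and are removed by fluoride at the end.

Step 13
Reactants: 22 2,4-bis(tert-butyldimethylsilyloxy)benzaldehyde
Product: 24 1-ethynyl-2,4-bis(tert-butyldimethylsilyloxy)benzene, via diazoalkene 23 (not isolated)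
Conditions: TMSCHN2, LDA, THF, −78 °C → rt; aq NH4Cl
Reagents that add atoms: (trimethylsilyl)diazomethane, C[Si](C)(C)C=[N+]=[N-]
Why: Colvin rearrangement: lithiated TMS-diazomethane adds to the aldehyde, Peterson elimination gives the diazoalkene, and loss of N2 with 1,2-hydride shift should give the terminal alkyne without the methanolic base that would cleave the aryl silyl ethers.

Step 14
Reactants: 20 (R)-5-hydroxy-7-methoxy-2,2-dimethyl-3-(3-methylbut-2-en-1-yl)chroman-6-carbaldehyde; 24 1-ethynyl-2,4-bis(tert-butyldimethylsilyloxy)benzene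
Product: 25 (E)-3-[2,4-bis(tert-butyldimethylsilyloxy)phenyl]-1-[(3R)-5-hydroxy-7-methoxy-2,2-dimethyl-3-(3-methylbut-2-en-1-yl)chroman-6-yl]prop-2-en-1-one
Conditions: [Rh(cod)Cl]2 (2.5 mol%), dppf (5 mol%), Na2CO3 (5 mol%), toluene, 80 °C, slow addition of 24
Reagents that add atoms: none
Why: The carbonate-generated rhodium(I) phenoxide of the C5–OH should insert into the adjacent formyl C–H bond to give an acyl–Rh(III)–hydride held in a five-membered O,C-chelate that resists decarbonylation; syn insertion of the terminal alkyne into Rh–H and C–C reductive elimination then join the acyl carbon to the alkyne terminus and release Rh(I). The closest known reaction type is the Rh/diphosphine-catalysed intermolecular hydroacylation of alkynes with salicylaldehydes. No ring is closed and no stereocentre is formed; the only new stereo-element, the E enone, follows from syn hydrometalation and retentive reductive elimination, and the C3 centre is remote and untouched. The step needs anti-Markovnikov regioselectivity (Rh on the terminal carbon), for which the terminal alkyne and the bulky ortho-silyloxyaryl group on the internal carbon are relied on, and chemoselectivity for the alkyne over the trisubstituted prenyl alkene, which should not insert into Rh–H at this temperature. Slow addition of the alkyne limits Rh-induced oligomerisation, and the low carbonate loading together with the strong C5–OH···O=C hydrogen bond should keep the product from closing to the flavanone.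

Step 15
Reactants: 25 (E)-3-[2,4-bis(tert-butyldimethylsilyloxy)phenyl]-1-[(3R)-5-hydroxy-7-methoxy-2,2-dimethyl-3-(3-methylbut-2-en-1-yl)chroman-6-yl]prop-2-en-1-one
Product: 26 (E)-3-(2,4-dihydroxyphenyl)-1-[(3R)-5-hydroxy-7-methoxy-2,2-dimethyl-3-(3-methylbut-2-en-1-yl)chroman-6-yl]prop-2-en-1-one (CNP0333857.1)
Conditions: TBAF, AcOH (1:1), THF, 0 °C
Reagents that add atoms: none
Why: Fluoride should cleave the two aryl Si–O bonds rapidly at 0 °C, and the acetic acid buffer keeps the phenols protonated so that neither oxa-Michael closure onto the enone nor E/Z scrambling is expected, while the prenyl group and the chroman are inert.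

**Compound list**

1 | 5-methoxyresorcinol | COc1cc(O)cc(O)c1 | starting material
2 | 1-methoxy-3,5-bis(methoxymethoxy)benzene | COCOc1cc(OC)cc(OCOC)c1 | intermediate
3 | [4-methoxy-2,6-bis(methoxymethoxy)phenyl]lithium | [Li]c1c(OCOC)cc(OC)cc1OCOC | intermediate
4 | 4-methoxy-2,6-bis(methoxymethoxy)benzaldehyde | COCOc1cc(OC)cc(OCOC)c1C=O | intermediate
5 | 2-[4-methoxy-2,6-bis(methoxymethoxy)benzylidene]malonic acid | COCOc1cc(OC)cc(OCOC)c1C=C(C(=O)O)C(=O)O | intermediate
6 | (E)-3-[4-methoxy-2,6-bis(methoxymethoxy)phenyl]acrylic acid | COCOc1cc(OC)cc(OCOC)c1/C=C/C(=O)O | intermediate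
7 | 3-[4-methoxy-2,6-bis(methoxymethoxy)phenyl]propanoic acid | COCOc1cc(OC)cc(OCOC)c1CCC(=O)O | intermediate
8 | (R)-4-benzyloxazolidin-2-one | O=C1N[C@H](Cc2ccccc2)CO1 | starting material
9 | 3-[4-methoxy-2,6-bis(methoxymethoxy)phenyl]propanoic pivalic anhydride | COCOc1cc(OC)cc(OCOC)c1CCC(=O)OC(=O)C(C)(C)C | intermediate
10 | (R)-4-benzyl-3-{3-[4-methoxy-2,6-bis(methoxymethoxy)phenyl]propanoyl}oxazolidin-2-one | COCOc1cc(OC)cc(OCOC)c1CCC(=O)N1C(=O)OC[C@H]1Cc1ccccc1 | intermediate
11 | sodium (Z)-enolate of 10 | COCOc1cc(OC)cc(OCOC)c1C/C=C(\[O-])N1C(=O)OC[C@H]1Cc1ccccc1.[Na+] | intermediate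
12 | (R)-4-benzyl-3-{(R)-2-[4-methoxy-2,6-bis(methoxymethoxy)benzyl]pent-4-enoyl}oxazolidin-2-one | C=CC[C@H](Cc1c(OCOC)cc(OC)cc1OCOC)C(=O)N1C(=O)OC[C@H]1Cc1ccccc1 | intermediate
13 | methyl (R)-2-[4-methoxy-2,6-bis(methoxymethoxy)benzyl]pent-4-enoate | C=CC[C@H](Cc1c(OCOC)cc(OC)cc1OCOC)C(=O)OC | intermediate
14 | (R)-3-[4-methoxy-2,6-bis(methoxymethoxy)benzyl]hex-5-en-2-one | C=CC[C@H](Cc1c(OCOC)cc(OC)cc1OCOC)C(C)=O | intermediate
15 | (R)-3-[4-methoxy-2,6-bis(methoxymethoxy)benzyl]-2-methylhex-5-en-2-ol | C=CC[C@H](Cc1c(OCOC)cc(OC)cc1OCOC)C(C)(C)O | intermediate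
16 | 2-[(2R)-2-(2-hydroxypropan-2-yl)pent-4-en-1-yl]-5-methoxybenzene-1,3-diol | C=CC[C@H](Cc1c(O)cc(OC)cc1O)C(C)(C)O | intermediate
17 | (R)-3-allyl-7-methoxy-2,2-dimethylchroman-5-ol | COc1cc2c(c(O)c1)C[C@@H](CC=C)C(C)(C)O2 | intermediate
18 | (R)-7-methoxy-2,2-dimethyl-3-(3-methylbut-2-en-1-yl)chroman-5-ol | COc1cc2c(c(O)c1)C[C@@H](CC=C(C)C)C(C)(C)O2 | intermediate
19 | (R)-6-(hydroxymethyl)-7-methoxy-2,2-dimethyl-3-(3-methylbut-2-en-1-yl)chroman-5-ol | COc1cc2c(c(O)c1CO)C[C@@H](CC=C(C)C)C(C)(C)O2 | intermediate
20 | (R)-5-hydroxy-7-methoxy-2,2-dimethyl-3-(3-methylbut-2-en-1-yl)chroman-6-carbaldehyde | COc1cc2c(c(O)c1C=O)C[C@@H](CC=C(C)C)C(C)(C)O2 | intermediate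
21 | 2,4-dihydroxybenzaldehyde | O=Cc1ccc(O)cc1O | starting material
22 | 2,4-bis(tert-butyldimethylsilyloxy)benzaldehyde | O=Cc1ccc(O[Si](C)(C)C(C)(C)C)cc1O[Si](C)(C)C(C)(C)C | intermediate
23 | 1-(2-diazovinyl)-2,4-bis(tert-butyldimethylsilyloxy)benzene | [N-]=[N+]=C=Cc1ccc(O[Si](C)(C)C(C)(C)C)cc1O[Si](C)(C)C(C)(C)C | intermediate
24 | 1-ethynyl-2,4-bis(tert-butyldimethylsilyloxy)benzene | C#Cc1ccc(O[Si](C)(C)C(C)(C)C)cc1O[Si](C)(C)C(C)(C)C | intermediate
25 | (E)-3-[2,4-bis(tert-butyldimethylsilyloxy)phenyl]-1-[(3R)-5-hydroxy-7-methoxy-2,2-dimethyl-3-(3-methylbut-2-en-1-yl)chroman-6-yl]prop-2-en-1-one | COc1cc2c(c(O)c1C(=O)/C=C/c1ccc(O[Si](C)(C)C(C)(C)C)cc1O[Si](C)(C)C(C)(C)C)C[C@@H](CC=C(C)C)C(C)(C)O2 | intermediate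
26 | (E)-3-(2,4-dihydroxyphenyl)-1-[(3R)-5-hydroxy-7-methoxy-2,2-dimethyl-3-(3-methylbut-2-en-1-yl)chroman-6-yl]prop-2-en-1-one | COc1cc2c(c(O)c1C(=O)/C=C/c1ccc(O)cc1O)C[C@@H](CC=C(C)C)C(C)(C)O2 | target

**Step count**

Total step count: 15. Longest linear sequence: 13 steps (steps 1–11, 14, 15).

**Steps most likely to fail, with fallbacks**

Step 14. The risk is Markovnikov insertion of the arylacetylene into Rh–H (giving the branched 1,1-disubstituted enone), Rh-induced oligomerisation of the alkyne, or decarbonylation of the acyl rhodium. The fallback sets out from 24 and 20 and comes back at 25. Hydrozirconation of 24 with Cp2Zr(H)Cl in THF followed by iodinolysis should give (E)-1-(2-iodovinyl)-2,4-bis(tert-butyldimethylsilyloxy)benzene F1, with the regiochemistry and E geometry fixed by syn addition of Zr–H. Nozaki–Hiyama–Kishi coupling of F1 with 20 (CrCl2, cat. NiCl2, DMF, rt), which tolerates the free phenol, should give the allylic alcohol F2 as a mixture of carbinol epimers. Oxidation with activated MnO2 in CH2Cl2 should then give 25 with the same ketone carbon–α-carbon bond in place.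

Step 9. The risk is E1 elimination or hydride shift at the tertiary cation competing with capture by the phenol (loss of material or erosion of the C3 configuration), and alkylation of the freed, electron-rich ring by methoxymethyl cations while the mixture is heated. The fallback makes the ether bond by cross-coupling instead of cation capture; it sets out from 12 and comes back at 17. HCl in MeOH at rt should remove both MOM groups of 12, and a liberated phenol should displace the auxiliary to give (R)-3-allyl-5-hydroxy-7-methoxychroman-2-one F3. Triflation of the remaining phenol (Tf2O, pyridine, CH2Cl2, 0 °C) should give the lactone aryl triflate F4. MeMgBr (THF, −78 → 0 °C) should open the lactone by double addition to give the phenol tertiary alcohol aryl triflate F5. Pd-catalysed intramolecular C–O coupling of the tertiary alcohol with the aryl triflate (Pd(OAc)2, a di-tert-butylbiarylphosphine, Cs2CO3, toluene, 80 °C) should close the pyran ring without a cation and give 17, the former lactone oxygen becoming the C5–OH.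

Step 13. The risk is silyl migration from the ortho phenol oxygen to the alkoxide adduct, or cleavage of the aryl silyl ethers by the strongly basic reagent, before Peterson elimination. The fallback sets out from 22 and comes back at 24. Dibromo-olefination (CBr4, PPh3, CH2Cl2, 0 °C) should give the neutral 1-(2,2-dibromovinyl)-2,4-bis(tert-butyldimethylsilyloxy)benzene F6. Treatment with n-BuLi (2.2 equiv, THF, −78 °C) and aqueous NH4Cl quench (Corey–Fuchs sequence) should give 24.

**Further compounds**

F1 | step 14 | (E)-1-(2-iodovinyl)-2,4-bis(tert-butyldimethylsilyloxy)benzene | I/C=C/c1ccc(O[Si](C)(C)C(C)(C)C)cc1O[Si](C)(C)C(C)(C)C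
F2 | step 14 | (E)-3-[2,4-bis(tert-butyldimethylsilyloxy)phenyl]-1-[(3R)-5-hydroxy-7-methoxy-2,2-dimethyl-3-(3-methylbut-2-en-1-yl)chroman-6-yl]prop-2-en-1-ol (carbinol epimers) | COc1cc2c(c(O)c1C(O)/C=C/c1ccc(O[Si](C)(C)C(C)(C)C)cc1O[Si](C)(C)C(C)(C)C)C[C@@H](CC=C(C)C)C(C)(C)O2
F3 | step 9 | (R)-3-allyl-5-hydroxy-7-methoxychroman-2-one | COc1cc2c(c(O)c1)C[C@@H](CC=C)C(=O)O2
F4 | step 9 | (R)-3-allyl-7-methoxy-2-oxochroman-5-yl trifluoromethanesulfonate | COc1cc2c(c(OS(=O)(=O)C(F)(F)F)c1)C[C@@H](CC=C)C(=O)O2
F5 | step 9 | 3-hydroxy-2-[(2R)-2-(2-hydroxypropan-2-yl)pent-4-en-1-yl]-5-methoxyphenyl trifluoromethanesulfonate | C=CC[C@H](Cc1c(O)cc(OC)cc1OS(=O)(=O)C(F)(F)F)C(C)(C)O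
F6 | step 13 | 1-(2,2-dibromovinyl)-2,4-bis(tert-butyldimethylsilyloxy)benzene | BrC(Br)=Cc1ccc(O[Si](C)(C)C(C)(C)C)cc1O[Si](C)(C)C(C)(C)C
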